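**Retrosynthetic overview**

1. Target 30 is 7,9-di-O-angeloyl-7,8,9-trihydroxylongipinan-1-one; the angelates go on last (triol 25, transient silylation of the unhindered C8–OH), and C2 is inserted between C1 and C3 of the 2-nor ketone 22 by diazoalkane ring expansion.
2. Key disconnection: the cyclobutane bonds C4–C10 and C5–C11, made together by a transannular crossed enone–alkene [2+2] photocycloaddition of the ten-membered dienone 21.
3. Enabling feature: the cyclobutane C4–C5–C11–C10 carries the C1 ketone on C11 and is spanned 1,3 by C6–C9 (seven-membered ring) and by C1–C2–C3 (six-membered ring). With C2 left out, C10=C11–C1(=O)–C3–C4=C5 is a hexa-1,5-dien-3-one, the pattern that photocyclises crossed (rule of five).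
4. Macrocycle 21: C1–C11 by Nozaki–Hiyama–Kishi ring closure, C4=C5 by Julia–Kocienski coupling of aldehyde 11 with sulfone 15, C6–C7 by Brown reverse prenylation, the C10 methyl by alkyne carboalumination.
5. Stereochemical sources and ring order: C8/C9 from D-erythronolactone, C7 by reagent control, C3 from (R)-3-bromo-2-methylpropan-1-ol (it also steers the photocycloaddition); ten-membered ring first, then cyclobutane, cyclopentanone and cycloheptane in the key step, then cyclopentanone to cyclohexanone.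

Key step: step 15

Remark: locants are the longipinane locants of the target (C1 ketone, C2 CH2, C3 CHMe, C4 and C11 the cyclobutane CH next to C3 and C1, C5 the cyclobutane CH next to C6, C6 CMe2, C7–C9 the oxygenated carbons, C10 the methyl-bearing cyclobutane carbon); both acyl groups are read as angelates, (Z)-2-methylbut-2-enoates.

**Route**

Step 1
Reactants: 1 2,3-O-isopropylidene-D-erythronolactone
Product: 3 [(4R,5S)-5-ethynyl-2,2-dimethyl-1,3-dioxolan-4-yl]methanol, via 2,3-O-isopropylidene-D-erythrofuranose 2 (not isolated)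
Conditions: iBu2AlH, CH2Cl2, −78 °C; then MeOH, K2CO3, dimethyl (1-diazo-2-oxopropyl)phosphonate, 0 °C to rt
Reagents that add atoms: dimethyl (1-diazo-2-oxopropyl)phosphonate, CC(=O)C(=[N+]=[N-])P(=O)(OC)OC
Why: Partial reduction to the lactol and Seyferth–Gilbert homologation with the Ohira–Bestmann reagent in one pot should turn the lactol carbon into the terminal alkyne (future C10–C11) while the cis-dioxolane stereocentres (future C8 and C9) come unchanged from the chiral pool.

Step 2
Reactants: 3 [(4R,5S)-5-ethynyl-2,2-dimethyl-1,3-dioxolan-4-yl]methanol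
Product: 4 (4S,5S)-5-ethynyl-2,2-dimethyl-1,3-dioxolane-4-carbaldehyde
Conditions: Dess–Martin periodinane, NaHCO3, CH2Cl2, 0 °C; used crude
Reagents that add atoms: none
Why: Buffered Dess–Martin oxidation should give the α-alkoxy aldehyde without epimerising the cis-dioxolane.

Step 3
Reactants: 4 (4S,5S)-5-ethynyl-2,2-dimethyl-1,3-dioxolane-4-carbaldehyde; 5 3-methylbuta-1,2-diene
Product: 7 (1S)-1-[(4R,5S)-5-ethynyl-2,2-dimethyl-1,3-dioxolan-4-yl]-2,2-dimethylbut-3-en-1-ol, via (−)-B-prenyldiisopinocampheylborane 6 (not isolated)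
Conditions: (−)-diisopinocampheylborane [from (+)-α-pinene], 5, THF, −25 °C; then 4, −78 °C; then NaOH, H2O2
Reagents that add atoms: none
Why: In this Brown reverse prenylation the γ,γ-dimethylallylborane formed by hydroboration of the allene should add through its tertiary terminus in a chair transition state to the Si face of the aldehyde, so that reagent control (against the modest Felkin bias of the dioxolane) sets C7 as S and creates the quaternary C6.

Step 4
Reactants: 7 (1S)-1-[(4R,5S)-5-ethynyl-2,2-dimethyl-1,3-dioxolan-4-yl]-2,2-dimethylbut-3-en-1-ol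
Product: 8 {[(1S)-1-[(4S,5S)-5-ethynyl-2,2-dimethyl-1,3-dioxolan-4-yl]-2,2-dimethylbut-3-en-1-yl]oxy}triethylsilane
Conditions: Et3SiOTf, 2,6-lutidine, CH2Cl2, −78 to 0 °C
Reagents that add atoms: triethylsilyl trifluoromethanesulfonate, CC[Si](CC)(CC)OS(=O)(=O)C(F)(F)F
Why: Silylation with the silyl triflate should protect the hindered neopentylic C7 hydroxyl, which would otherwise allow retro-aldol cleavage once the C5 aldehyde is unveiled.

Step 5
Reactants: 8 {[(1S)-1-[(4S,5S)-5-ethynyl-2,2-dimethyl-1,3-dioxolan-4-yl]-2,2-dimethylbut-3-en-1-yl]oxy}triethylsilane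
Product: 10 {[(1S)-1-[(4S,5S)-5-[(E)-1-iodoprop-1-en-2-yl]-2,2-dimethyl-1,3-dioxolan-4-yl]-2,2-dimethylbut-3-en-1-yl]oxy}triethylsilane, via alkenyldimethylalane 9 (not isolated)
Conditions: Me3Al, (C5H5)2ZrCl2, H2O (1.5 equiv), CH2Cl2, −30 °C; then I2, THF, −30 to 0 °C
Reagents that add atoms: trimethylaluminium, C[Al](C)C; iodine, II
Why: Zirconium-catalysed Negishi carboalumination should add methyl and aluminium syn across the terminal alkyne with methyl on the internal carbon (C10), and iodinolysis with retention gives the (E)-alkenyl iodide, the monosubstituted alkene being inert.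

Step 6
Reactants: 10 {[(1S)-1-[(4S,5S)-5-[(E)-1-iodoprop-1-en-2-yl]-2,2-dimethyl-1,3-dioxolan-4-yl]-2,2-dimethylbut-3-en-1-yl]oxy}triethylsilane
Product: 11 (3S)-3-[(4S,5S)-5-[(E)-1-iodoprop-1-en-2-yl]-2,2-dimethyl-1,3-dioxolan-4-yl]-2,2-dimethyl-3-(triethylsilyloxy)propanal
Conditions: OsO4 (2 mol%), NaIO4, 2,6-lutidine, dioxane/H2O, rt
Reagents that add atoms: sodium periodate, [Na+].[O-]I(=O)(=O)=O (oxygen source, relayed by OsO4, O=[Os](=O)(=O)=O)
Why: Lemieux–Johnson cleavage should remove the terminal CH2 of the monosubstituted alkene (the iodoalkene is deactivated towards OsO4) and give the non-enolisable neopentylic aldehyde C5.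

Step 7
Reactants: 12 (R)-3-bromo-2-methylpropan-1-ol
Product: 13 (R)-2-methyl-3-[(1-phenyl-1H-tetrazol-5-yl)sulfanyl]propan-1-ol
Conditions: 1-phenyl-1H-tetrazole-5-thiol, K2CO3, DMF, 60 °C
Reagents that add atoms: 1-phenyl-1H-tetrazole-5-thiol, Sc1nnnn1-c1ccccc1
Why: SN2 displacement of the primary bromide by the thiolate should leave the purchased methyl stereocentre (future C3) untouched.

Step 8
Reactants: 13 (R)-2-methyl-3-[(1-phenyl-1H-tetrazol-5-yl)sulfanyl]propan-1-ol
Product: 14 (R)-2-methyl-3-[(1-phenyl-1H-tetrazol-5-yl)sulfonyl]propan-1-ol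
Conditions: (NH4)6Mo7O24·4H2O (10 mol%), 30% H2O2, EtOH, 0 °C to rt
Reagents that add atoms: hydrogen peroxide, OO
Why: Molybdate-catalysed peroxide oxidation should take the sulfide to the sulfone needed for the Julia–Kocienski olefination.

Step 9
Reactants: 14 (R)-2-methyl-3-[(1-phenyl-1H-tetrazol-5-yl)sulfonyl]propan-1-ol
Product: 15 5-{[(2R)-2-methyl-3-(triethylsilyloxy)propyl]sulfonyl}-1-phenyl-1H-tetrazole
Conditions: Et3SiCl, imidazole, CH2Cl2, 0 °C
Reagents that add atoms: chlorotriethylsilane, CC[Si](Cl)(CC)CC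
Why: Silylation should mask the primary hydroxyl so that the sulfone can be metalated cleanly.

Step 10
Reactants: 15 5-{[(2R)-2-methyl-3-(triethylsilyloxy)propyl]sulfonyl}-1-phenyl-1H-tetrazole; 11 (3S)-3-[(4S,5S)-5-[(E)-1-iodoprop-1-en-2-yl]-2,2-dimethyl-1,3-dioxolan-4-yl]-2,2-dimethyl-3-(triethylsilyloxy)propanal
Product: 16 (2S,3E,6S)-6-[(4S,5S)-5-[(E)-1-iodoprop-1-en-2-yl]-2,2-dimethyl-1,3-dioxolan-4-yl]-2,5,5-trimethyl-1,6-bis(triethylsilyloxy)hex-3-ene
Conditions: 15, KN(SiMe3)2, 1,2-dimethoxyethane, −60 °C; then 11, −60 °C to rt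
Reagents that add atoms: none
Why: Julia–Kocienski olefination of the hindered non-enolisable aldehyde with the phenyltetrazolyl sulfone should give the E-configured C4=C5 bond through Smiles rearrangement and anti elimination, with no new stereocentre and no epimerisable position.

Step 11
Reactants: 16 (2S,3E,6S)-6-[(4S,5S)-5-[(E)-1-iodoprop-1-en-2-yl]-2,2-dimethyl-1,3-dioxolan-4-yl]-2,5,5-trimethyl-1,6-bis(triethylsilyloxy)hex-3-ene
Product: 17 (2S,3E,6S)-6-[(4S,5S)-5-[(E)-1-iodoprop-1-en-2-yl]-2,2-dimethyl-1,3-dioxolan-4-yl]-2,5,5-trimethyl-6-(triethylsilyloxy)hex-3-en-1-ol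
Conditions: pyridinium p-toluenesulfonate (0.2 equiv), MeOH/CH2Cl2, 0 °C
Reagents that add atoms: none
Why: Acid-catalysed methanolysis should remove the unhindered primary silyl ether much faster than the neopentylic secondary one or the acetonide.

Step 12
Reactants: 17 (2S,3E,6S)-6-[(4S,5S)-5-[(E)-1-iodoprop-1-en-2-yl]-2,2-dimethyl-1,3-dioxolan-4-yl]-2,5,5-trimethyl-6-(triethylsilyloxy)hex-3-en-1-ol
Product: 18 (2S,3E,6S)-6-[(4S,5S)-5-[(E)-1-iodoprop-1-en-2-yl]-2,2-dimethyl-1,3-dioxolan-4-yl]-2,5,5-trimethyl-6-(triethylsilyloxy)hex-3-enal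
Conditions: Dess–Martin periodinane, NaHCO3, CH2Cl2, 0 °C; crude aldehyde used at once
Reagents that add atoms: none
Why: Buffered Dess–Martin oxidation should give the α-methyl β,γ-unsaturated aldehyde under non-basic conditions that avoid conjugation of the double bond and epimerisation at C3.

Step 13
Reactants: 18 (2S,3E,6S)-6-[(4S,5S)-5-[(E)-1-iodoprop-1-en-2-yl]-2,2-dimethyl-1,3-dioxolan-4-yl]-2,5,5-trimethyl-6-(triethylsilyloxy)hex-3-enal
Product: 20 (2E,8E)-4,5-(isopropylidenedioxy)-3,7,7,10-tetramethyl-6-(triethylsilyloxy)cyclodeca-2,8-dien-1-ol, via alkenylchromium dichloride 19 (not isolated)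
Conditions: CrCl2 (10 equiv), NiCl2 (5 mol%), DMSO/THF, rt, 0.003 M, syringe-pump addition
Reagents that add atoms: none
Why: The intramolecular Nozaki–Hiyama–Kishi reaction (nickel-catalysed formation of the alkenyl trivalent chromium species, which adds chemoselectively to the aldehyde) should close the ten-membered ring at C1–C11 with the cis-dioxolane and the gem-dimethyl group as turn elements, and the C1 carbinol configuration is immaterial because it is oxidised next.

Step 14
Reactants: 20 (2E,8E)-4,5-(isopropylidenedioxy)-3,7,7,10-tetramethyl-6-(triethylsilyloxy)cyclodeca-2,8-dien-1-ol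
Product: 21 (2E,8E)-4,5-(isopropylidenedioxy)-3,7,7,10-tetramethyl-6-(triethylsilyloxy)cyclodeca-2,8-dien-1-one
Conditions: Dess–Martin periodinane, NaHCO3, CH2Cl2, 0 °C; filtration through neutral alumina, used directly
Reagents that add atoms: none
Why: Oxidation of the allylic alcohol should give the ketone that is α,β-unsaturated on one side and β,γ-unsaturated on the other under neutral conditions, so that C3 keeps its configuration.

Step 15
Reactants: 21 (2E,8E)-4,5-(isopropylidenedioxy)-3,7,7,10-tetramethyl-6-(triethylsilyloxy)cyclodeca-2,8-dien-1-one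
Product: 22 8,9-O-isopropylidene-7-O-triethylsilyl-7,8,9-trihydroxy-2-norlongipinan-1-one
Conditions: hν (350 nm, Pyrex), degassed cyclohexane, 0.005 M, rt
Reagents that add atoms: none
Why: Excitation (n→π*) and intersystem crossing give the enone triplet, whose β-carbon C10 bonds to C4 to form a triplet 1,4-biradical (α-acyl radical at C11, secondary radical at C5) that closes the C5–C11 bond after spin inversion. The closest known reaction type is the crossed intramolecular (including transannular) enone–alkene [2+2] photocycloaddition of hexa-1,5-dien-3-ones to bicyclo[2.1.1]hexan-2-ones. The cyclopentanone ring (C1, C3, C4, C10, C11) closes 5-exo on the C4=C5 bond (rule of five), the cyclobutane closes by 1,4-biradical recombination, and the cycloheptane results from the same transannular C4–C10 bond (7-endo with respect to C4=C5). The mutual configuration of C4, C5, C10 and C11 is dictated by ring topology, since the two-carbon bridge C1–C3 and the four-carbon bridge C6–C9 must leave the cyclobutane on opposite faces, which puts the C10 methyl syn to the C1–C3 bridge; the absolute sense is controlled by C3, whose methyl should come to lie on the side of the hydrogen-bearing bridge carbon C5 because the alternative presses it against the C10 methyl. The step needs crossed instead of straight regiochemistry, secured by the two-atom C1–C3 link (a straight closure would require a four-membered first ring), and the correct facial pairing, secured by the C3 stereocentre with the cis-dioxolane and gem-dimethyl group restricting the macrocycle; E/Z isomerisation of the excited enone is harmless because both isomers converge on the same biradical. Long-wavelength irradiation in the conjugated enone band is chosen to disfavour α-cleavage (1,3-acyl shift) of the β,γ-unsaturated ketone.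

Step 16
Reactants: 22 8,9-O-isopropylidene-7-O-triethylsilyl-7,8,9-trihydroxy-2-norlongipinan-1-one
Product: 24 8,9-O-isopropylidene-7-O-triethylsilyl-7,8,9-trihydroxylongipinan-1-one, via α-trimethylsilyl ketone 23 (not isolated)
Conditions: Me3SiCHN2, Me3Al, CH2Cl2, −78 to −20 °C; then K2CO3, MeOH, rt
Reagents that add atoms: (trimethylsilyl)diazomethane, C[Si](C)(C)C=[N+]=[N-]
Why: Lewis-acid-promoted diazoalkane ring expansion (a Tiffeneau–Demjanov-type 1,2-shift in the diazonium betaine) should insert C2 between C1 and C3 by migration of the less encumbered non-bridgehead carbon C3 with retention, so that the C3 configuration brought in with 12 becomes that of the target, and methanolysis removes the α-silyl group.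

Step 17
Reactants: 24 8,9-O-isopropylidene-7-O-triethylsilyl-7,8,9-trihydroxylongipinan-1-one
Product: 25 7,8,9-trihydroxylongipinan-1-one
Conditions: CF3CO2H/H2O/THF (1:1:4), 0 °C to rt
Reagents that add atoms: none
Why: Mild aqueous acid should hydrolyse the silyl ether and the acetonide in one operation without opening the cyclobutyl ketone.

Step 18
Reactants: 25 7,8,9-trihydroxylongipinan-1-one
Product: 26 8-O-triethylsilyl-7,8,9-trihydroxylongipinan-1-one
Conditions: Et3SiCl (1.05 equiv), imidazole, DMF/CH2Cl2, −40 °C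
Reagents that add atoms: chlorotriethylsilane, CC[Si](Cl)(CC)CC
Why: Kinetic silylation should select the C8 hydroxyl, the only one not flanked by a quaternary carbon (C7–OH is neopentylic to C6 and C9–OH to C10).

Step 19
Reactants: 26 8-O-triethylsilyl-7,8,9-trihydroxylongipinan-1-one; 27 angelic acid
Product: 29 7,9-di-O-angeloyl-8-O-triethylsilyl-7,8,9-trihydroxylongipinan-1-one, via angelic 2,4,6-trichlorobenzoic anhydride 28 (not isolated)
Conditions: 27 (6 equiv), 2,4,6-trichlorobenzoyl chloride, Et3N, toluene, rt; then 26, 80 °C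
Reagents that add atoms: none
Why: Acylation with the preformed Yamaguchi mixed anhydride in the absence of nucleophilic catalysts should esterify both hindered secondary hydroxyls while keeping the Z (angelate) geometry, which nucleophilic amine catalysts tend to isomerise to the tiglate.

Step 20
Reactants: 29 7,9-di-O-angeloyl-8-O-triethylsilyl-7,8,9-trihydroxylongipinan-1-one
Product: 30 CNP0303821.1 (7,9-di-O-angeloyl-7,8,9-trihydroxylongipinan-1-one)
Conditions: HF·pyridine, pyridine, THF, 0 °C to rt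
Reagents that add atoms: none
Why: Buffered fluoride desilylation should free the C8 hydroxyl under slightly acidic conditions that avoid acyl migration and angelate isomerisation.

**Compound list**

1 | 2,3-O-isopropylidene-D-erythronolactone, (3aR,6aR)-2,2-dimethyldihydrofuro[3,4-d][1,3]dioxol-4(3aH)-one | O=C1OC[C@H]2OC(C)(C)O[C@@H]12 | starting material
2 | 2,3-O-isopropylidene-D-erythrofuranose (lactol, both anomers) | OC1OC[C@H]2OC(C)(C)O[C@@H]12 | intermediate (not isolated)
3 | [(4R,5S)-5-ethynyl-2,2-dimethyl-1,3-dioxolan-4-yl]methanol | C#C[C@@H]1OC(C)(C)O[C@@H]1CO | intermediate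
4 | (4S,5S)-5-ethynyl-2,2-dimethyl-1,3-dioxolane-4-carbaldehyde | C#C[C@@H]1OC(C)(C)O[C@@H]1C=O | intermediate
5 | 3-methylbuta-1,2-diene | CC(C)=C=C | starting material
6 | (−)-B-(3-methylbut-2-en-1-yl)diisopinocampheylborane | CC(C)=CCB([C@@H]1C[C@@H]2C[C@H]([C@H]1C)C2(C)C)[C@@H]1C[C@@H]2C[C@H]([C@H]1C)C2(C)C | intermediate (not isolated)
7 | (1S)-1-[(4R,5S)-5-ethynyl-2,2-dimethyl-1,3-dioxolan-4-yl]-2,2-dimethylbut-3-en-1-ol | C#C[C@@H]1OC(C)(C)O[C@@H]1[C@@H](O)C(C)(C)C=C | intermediate
8 | {[(1S)-1-[(4S,5S)-5-ethynyl-2,2-dimethyl-1,3-dioxolan-4-yl]-2,2-dimethylbut-3-en-1-yl]oxy}triethylsilane | C#C[C@@H]1OC(C)(C)O[C@@H]1[C@@H](O[Si](CC)(CC)CC)C(C)(C)C=C | intermediate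
9 | (E)-alkenyldimethylalane from 8 (methyl on the internal carbon, methyl and aluminium cis) | C[Al](C)/C=C(\C)[C@@H]1OC(C)(C)O[C@@H]1[C@@H](O[Si](CC)(CC)CC)C(C)(C)C=C | intermediate (not isolated)
10 | {[(1S)-1-[(4S,5S)-5-[(E)-1-iodoprop-1-en-2-yl]-2,2-dimethyl-1,3-dioxolan-4-yl]-2,2-dimethylbut-3-en-1-yl]oxy}triethylsilane | I/C=C(\C)[C@@H]1OC(C)(C)O[C@@H]1[C@@H](O[Si](CC)(CC)CC)C(C)(C)C=C | intermediate
11 | (3S)-3-[(4S,5S)-5-[(E)-1-iodoprop-1-en-2-yl]-2,2-dimethyl-1,3-dioxolan-4-yl]-2,2-dimethyl-3-(triethylsilyloxy)propanal | I/C=C(\C)[C@@H]1OC(C)(C)O[C@@H]1[C@@H](O[Si](CC)(CC)CC)C(C)(C)C=O | intermediate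
12 | (R)-3-bromo-2-methylpropan-1-ol | OC[C@@H](C)CBr | starting material
13 | (R)-2-methyl-3-[(1-phenyl-1H-tetrazol-5-yl)sulfanyl]propan-1-ol | OC[C@@H](C)CSc1nnnn1-c1ccccc1 | intermediate
14 | (R)-2-methyl-3-[(1-phenyl-1H-tetrazol-5-yl)sulfonyl]propan-1-ol | OC[C@@H](C)CS(=O)(=O)c1nnnn1-c1ccccc1 | intermediate
15 | 5-{[(2R)-2-methyl-3-(triethylsilyloxy)propyl]sulfonyl}-1-phenyl-1H-tetrazole | CC[Si](CC)(CC)OC[C@@H](C)CS(=O)(=O)c1nnnn1-c1ccccc1 | intermediate
16 | (2S,3E,6S)-6-[(4S,5S)-5-[(E)-1-iodoprop-1-en-2-yl]-2,2-dimethyl-1,3-dioxolan-4-yl]-2,5,5-trimethyl-1,6-bis(triethylsilyloxy)hex-3-ene | I/C=C(\C)[C@@H]1OC(C)(C)O[C@@H]1[C@@H](O[Si](CC)(CC)CC)C(C)(C)/C=C/[C@H](C)CO[Si](CC)(CC)CC | intermediate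
17 | (2S,3E,6S)-6-[(4S,5S)-5-[(E)-1-iodoprop-1-en-2-yl]-2,2-dimethyl-1,3-dioxolan-4-yl]-2,5,5-trimethyl-6-(triethylsilyloxy)hex-3-en-1-ol | I/C=C(\C)[C@@H]1OC(C)(C)O[C@@H]1[C@@H](O[Si](CC)(CC)CC)C(C)(C)/C=C/[C@H](C)CO | intermediate
18 | (2S,3E,6S)-6-[(4S,5S)-5-[(E)-1-iodoprop-1-en-2-yl]-2,2-dimethyl-1,3-dioxolan-4-yl]-2,5,5-trimethyl-6-(triethylsilyloxy)hex-3-enal | I/C=C(\C)[C@@H]1OC(C)(C)O[C@@H]1[C@@H](O[Si](CC)(CC)CC)C(C)(C)/C=C/[C@H](C)C=O | intermediate
19 | alkenylchromium dichloride from 18 (trivalent chromium in place of iodine) | Cl[Cr](Cl)/C=C(\C)[C@@H]1OC(C)(C)O[C@@H]1[C@@H](O[Si](CC)(CC)CC)C(C)(C)/C=C/[C@H](C)C=O | intermediate (not isolated)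
20 | (2E,8E)-4,5-(isopropylidenedioxy)-3,7,7,10-tetramethyl-6-(triethylsilyloxy)cyclodeca-2,8-dien-1-ol (C1 epimers; the four other stereocentres as in 18, cis-dioxolane) | OC1/C=C(\C)[C@@H]2OC(C)(C)O[C@@H]2[C@@H](O[Si](CC)(CC)CC)C(C)(C)/C=C/[C@@H]1C | intermediate
21 | (2E,8E)-4,5-(isopropylidenedioxy)-3,7,7,10-tetramethyl-6-(triethylsilyloxy)cyclodeca-2,8-dien-1-one (stereocentres as in 18) | O=C1/C=C(\C)[C@@H]2OC(C)(C)O[C@@H]2[C@@H](O[Si](CC)(CC)CC)C(C)(C)/C=C/[C@@H]1C | intermediate
22 | 8,9-O-isopropylidene-7-O-triethylsilyl-7,8,9-trihydroxy-2-norlongipinan-1-one (C1 bonded to C3; bicyclo[2.1.1]hexan-2-one fused to the cycloheptane; C3 methyl on the side of the C5 bridge) | CC[Si](CC)(CC)O[C@@H]1[C@H]4OC(C)(C)O[C@H]4[C@]2(C)[C@@H]3[C@@H]([C@H]2C(=O)[C@H]3C)C1(C)C | intermediate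
23 | 2-(trimethylsilyl) derivative of 24 (α-silyl ketone, C2 epimers) | CC[Si](CC)(CC)O[C@@H]1[C@H]4OC(C)(C)O[C@H]4[C@]2(C)[C@@H]3[C@@H]([C@H]2C(=O)C([Si](C)(C)C)[C@H]3C)C1(C)C | intermediate (not isolated)
24 | 8,9-O-isopropylidene-7-O-triethylsilyl-7,8,9-trihydroxylongipinan-1-one (all stereocentres as in the target) | CC[Si](CC)(CC)O[C@@H]1[C@H]4OC(C)(C)O[C@H]4[C@]2(C)[C@@H]3[C@@H]([C@H]2C(=O)C[C@H]3C)C1(C)C | intermediate
25 | 7,8,9-trihydroxylongipinan-1-one (stereocentres as in the target) | O[C@@H]1[C@@H](O)[C@@H](O)[C@]2(C)[C@@H]3[C@@H]([C@H]2C(=O)C[C@H]3C)C1(C)C | intermediate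
26 | 8-O-triethylsilyl-7,8,9-trihydroxylongipinan-1-one | O[C@@H]1[C@@H](O[Si](CC)(CC)CC)[C@@H](O)[C@]2(C)[C@@H]3[C@@H]([C@H]2C(=O)C[C@H]3C)C1(C)C | intermediate
27 | angelic acid, (Z)-2-methylbut-2-enoic acid | C/C=C(/C)C(=O)O | starting material
28 | angelic 2,4,6-trichlorobenzoic anhydride | C/C=C(/C)C(=O)OC(=O)c1c(Cl)cc(Cl)cc1Cl | intermediate (not isolated)
29 | 7,9-di-O-angeloyl-8-O-triethylsilyl-7,8,9-trihydroxylongipinan-1-one | C/C=C(/C)C(=O)O[C@@H]1[C@@H](O[Si](CC)(CC)CC)[C@@H](OC(=O)/C(C)=C\C)[C@]2(C)[C@@H]3[C@@H]([C@H]2C(=O)C[C@H]3C)C1(C)C | intermediate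
30 | CNP0303821.1, 7,9-di-O-angeloyl-7,8,9-trihydroxylongipinan-1-one | C/C=C(/C)C(=O)O[C@@H]1[C@@H](O)[C@@H](OC(=O)/C(C)=C\C)[C@]2(C)[C@@H]3[C@@H]([C@H]2C(=O)C[C@H]3C)C1(C)C | target

**Step count and risks**

Total step count: 20. Longest linear sequence: 17 (steps 1–6 and 10–20; the sulfone branch, steps 7–9, joins at step 10).

Step 13 (ring closure to the ten-membered dienol). The closure may be slow because of medium-ring strain, so that intermolecular coupling and isomerisation of the β,γ-unsaturated aldehyde into conjugation (with loss of the C3 configuration) overtake it. The fallback closes the ring at the C4=C5 double bond instead, after the C1–C11 bond has been made intermolecularly; it sets out from alkenyl iodide 10 and hydroxy sulfide 13 and comes back to the route at 20. Sulfide 13 is oxidised with Dess–Martin periodinane to (R)-2-methyl-3-[(1-phenyl-1H-tetrazol-5-yl)sulfanyl]propanal F1. Intermolecular Nozaki–Hiyama–Kishi coupling of 10 with F1 (CrCl2, catalytic NiCl2, DMSO) should give the allylic alcohol F2 as C1 epimers. Silylation (Et3SiCl, imidazole) gives the bis(triethylsilyl) ether F3, and molybdate/H2O2 oxidation gives the sulfone F4. Lemieux–Johnson cleavage of the terminal vinyl group, which should outpace the trisubstituted olefin flanked by two oxygenated carbons, gives the sulfone aldehyde F5. Intramolecular Julia–Kocienski olefination (KN(SiMe3)2, DME, high dilution) of this non-enolisable aldehyde should give the macrocyclic bis(triethylsilyl) ether F6. Pyridinium p-toluenesulfonate in MeOH then removes the allylic silyl ether selectively and delivers 20.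

Step 15 (transannular photocycloaddition). The excited enone may decay without bonding (E/Z isomerisation), the β,γ-unsaturated ketone may undergo α-cleavage and 1,3-acyl shift, or the two olefins may pair with insufficient facial preference. The fallback avoids the enone triplet: it sets out from dienol 20 and comes back at 22. Photobicyclisation of the 1,5-diene catalysed by monovalent copper ((CuOTf)2·C6H6, Et2O, 254 nm), with the allylic hydroxyl as an additional ligand, should give the tricyclic alcohol F7 by the same crossed transannular union of C4=C5 with C10=C11. Dess–Martin oxidation of F7 gives 22.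

Step 16 (one-carbon ring expansion). The bridgehead carbon C11 may migrate instead of C3, which would give the regioisomeric ketone, or the Lewis acid may attack the acetal. The fallback fixes the regiochemistry by enolisation; it sets out from 22 and comes back at 24. Soft enolisation (Me3SiOTf, Et3N) can occur only towards C3, because C11 is a bridgehead, and gives the trimethylsilyl enol ether F8. Cyclopropanation (Et2Zn, CH2I2) gives the siloxycyclopropane F9; either epimer serves. FeCl3 in DMF opens the internal bond (Saegusa–Ito ring expansion) to the β-chloro ketone F10, which NaOAc in MeOH converts into the ring-expanded enone F11 (C2=C3). Luche reduction (NaBH4, CeCl3·7H2O) should deliver hydride from the open side of the C5 bridge and give the allylic alcohol F12 with the hydroxyl on the face of the C10 bridge. Hydroxyl-directed hydrogenation with [Ir(cod)(PCy3)(py)]PF6 and H2 then adds hydrogen to C3 from that face, so that the methyl ends on the side of C5 in the saturated alcohol F13. Dess–Martin oxidation of F13 gives 24.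

Further compounds
F1 | step 13 | (R)-2-methyl-3-[(1-phenyl-1H-tetrazol-5-yl)sulfanyl]propanal | O=C[C@@H](C)CSc1nnnn1-c1ccccc1
F2 | step 13 | allylic alcohol from 10 and F1 (C1 epimers; C1–C11 bond formed, terminal vinyl and sulfide retained) | OC(/C=C(\C)[C@@H]1OC(C)(C)O[C@@H]1[C@@H](O[Si](CC)(CC)CC)C(C)(C)C=C)[C@@H](C)CSc1nnnn1-c1ccccc1
F3 | step 13 | triethylsilyl ether of F2 | CC[Si](CC)(CC)OC(/C=C(\C)[C@@H]1OC(C)(C)O[C@@H]1[C@@H](O[Si](CC)(CC)CC)C(C)(C)C=C)[C@@H](C)CSc1nnnn1-c1ccccc1
F4 | step 13 | sulfone from F3 | CC[Si](CC)(CC)OC(/C=C(\C)[C@@H]1OC(C)(C)O[C@@H]1[C@@H](O[Si](CC)(CC)CC)C(C)(C)C=C)[C@@H](C)CS(=O)(=O)c1nnnn1-c1ccccc1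
F5 | step 13 | sulfone aldehyde from F4 (C5 aldehyde) | CC[Si](CC)(CC)OC(/C=C(\C)[C@@H]1OC(C)(C)O[C@@H]1[C@@H](O[Si](CC)(CC)CC)C(C)(C)C=O)[C@@H](C)CS(=O)(=O)c1nnnn1-c1ccccc1
F6 | step 13 | triethylsilyl ether of 20 (macrocyclic bis(triethylsilyl) ether) | CC[Si](CC)(CC)OC1/C=C(\C)[C@@H]2OC(C)(C)O[C@@H]2[C@@H](O[Si](CC)(CC)CC)C(C)(C)/C=C/[C@@H]1C
F7 | step 15 | 8,9-O-isopropylidene-7-O-triethylsilyl-2-norlongipinane-1,7,8,9-tetrol (C1 epimers; the alcohol corresponding to 22) | CC[Si](CC)(CC)O[C@@H]1[C@H]4OC(C)(C)O[C@H]4[C@]2(C)[C@@H]3[C@@H]([C@H]2C(O)[C@H]3C)C1(C)C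
F8 | step 16 | trimethylsilyl enol ether of 22 (C1=C3) | CC[Si](CC)(CC)O[C@@H]1[C@H]4OC(C)(C)O[C@H]4[C@]2(C)[C@@H]3[C@@H]([C@H]2C(O[Si](C)(C)C)=C3C)C1(C)C
F9 | step 16 | siloxycyclopropane from F8 (CH2 bridging C1 and C3, added from the side of the C5 bridge) | CC[Si](CC)(CC)O[C@@H]1[C@H]4OC(C)(C)O[C@H]4[C@]2(C)[C@@H]3[C@@H]([C@H]2[C@@]5(O[Si](C)(C)C)C[C@@]35C)C1(C)C
F10 | step 16 | 3-chloro derivative of 24 (β-chloro ketone, C3 epimers) | CC[Si](CC)(CC)O[C@@H]1[C@H]4OC(C)(C)O[C@H]4[C@]2(C)[C@@H]3[C@@H]([C@H]2C(=O)CC3(C)Cl)C1(C)C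
F11 | step 16 | 8,9-O-isopropylidene-7-O-triethylsilyl-7,8,9-trihydroxylongipin-2-en-1-one | CC[Si](CC)(CC)O[C@@H]1[C@H]4OC(C)(C)O[C@H]4[C@]2(C)[C@@H]3[C@@H]([C@H]2C(=O)C=C3C)C1(C)C
F12 | step 16 | allylic alcohol from F11 (C1 hydroxyl on the face of the C10 bridge) | CC[Si](CC)(CC)O[C@@H]1[C@H]4OC(C)(C)O[C@H]4[C@]2(C)[C@@H]3[C@@H]([C@H]2[C@H](O)C=C3C)C1(C)C
F13 | step 16 | saturated alcohol from F12 (C3 as in the target; the alcohol corresponding to 24) | CC[Si](CC)(CC)O[C@@H]1[C@H]4OC(C)(C)O[C@H]4[C@]2(C)[C@@H]3[C@@H]([C@H]2[C@H](O)C[C@H]3C)C1(C)C
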